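The runs were computed with constants of no real substance, noise included.

Add up the first autumn reading and a leftover appears: 1.70% of the charge stands in no column. The free catalyst is 1.72% of that charge, about the same size. So take the catalyst's share of the charge as your ruler.

| setting | autumn | dawn | flask |
|---|---|---|---|
| left-handed substrate | 0.032 M | 0.051 M | 0.023 M |
| right-handed substrate | 0.032 M | 0.051 M | 0.023 M |
| solid reagent | 0.023 M | 0.023 M | 0.0230 M |
| free catalyst | 1.1 mM | 1.1 mM | 1.1 mM |
| remark | run made earlier | run made earlier |  |
| time |  |  | 10 h |

| run | time / h | left-handed substrate / % | right-handed substrate / % | left-handed product / % |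
|---|---|---|---|---|
| autumn | 1.50 | 48.7 | 49.6 | 0 |
| autumn | 4.00 | 48.0 | 50.2 | 0.4 |
| autumn | 8.00 | 46.5 | 49.6 | 2.8 |
| autumn | 12.0 | 44.2 | 47.7 | 5.9 |
| dawn | 3.00 | 48.3 | 48.9 | 0.6 |
| dawn | 6.00 | 47.5 | 49.1 | 1.5 |
| dawn | 10.0 | 45.7 | 49.1 | 3.7 |
| dawn | 12.0 | 45.8 | 49.1 | 4.7 |

(scatter of a reading: 0.5 percentage points)

- part of the left-handed substrate and right-handed substrate charged together that has reacted at 10 h
- excess of left-handed product over right-handed product in the product at 10 h
- excess of right-handed substrate over left-handed substrate among what is left of the two at 10 h

- free catalyst is single-handed; left-handed substrate and right-handed substrate are mirror images of each other, charged as a racemate, each of them at the stated concentration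
- given per volume of solution although it is solid: solid reagent
- at the start none of the solid reagent is in solution
- an excess is the difference of the two amounts in percent of their sum
- an excess is below zero if the other one leads

A catalyst works in turns, and each turn makes one molecule of product. Divide left-handed product by catalyst, both as fractions of the charge, and you have turns per catalyst, the turnover number.

At 10 h the autumn run stands midway between its readings at 8.00 h and 12.0 h. That gives 2.53 turns. The dawn run, with more substrate, gives 3.43 turns. Both runs hold the same catalyst and solid reagent as the new flask, whose substrate is lower than in either.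

Draw a straight line through the two runs and follow it down to the new flask. I get 2.10, and I carry this as the new flask's left-handed product per catalyst at the asked time. It is an estimate, a straight line taken below both runs, and each reading behind it has a scatter of 0.5 percentage points.

Catalyst is 2.39% of the new flask's charge, so I expect 5.02% of left-handed product. The runs have no column for right-handed product, so my reckoning stops there.

The forecast gave 5% reacted, a product excess of 78% and a substrate excess of 3.8%, with about 4% left-handed product against my figure, holding that “the rate is nearly zero-order in substrate”.

The new flask gives 7.27% reacted, a product excess of 63.4% and a substrate excess of 5.25%.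

    free catalyst + left-handed substrate ⇌ catalyst intermediate A (K = 23.0 M⁻¹, k = 2900 M⁻¹ h⁻¹)
    free catalyst + right-handed substrate ⇌ catalyst intermediate B (K = 13.0 M⁻¹, k = 4500 M⁻¹ h⁻¹)
    partner + catalyst intermediate A → free catalyst + left-handed product (k = 73.0 M⁻¹ h⁻¹)
    partner + catalyst intermediate B → free catalyst + right-handed product (k = 18.0 M⁻¹ h⁻¹)
    left-handed product ⇌ right-handed product (k = 0.0200 h⁻¹)
    solid reagent ⇌ partner, rate k6*(cs6 - [partner]) while solid is left; crystals form when [partner] > cs6 (solubility = 19.0 mM, k = 0.260 h⁻¹)
    partner → decomposed reagent (k = 0.00970 h⁻¹)

The product excess in the new flask was 72.6% at 2.50 h and had fallen by the asked time. Its 5.10% of left-handed product is 2.13 turns, against the 2.10 I carried.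

Now give the same flask 0.0019 M of free catalyst, which is 4.13% of the charge. The carried 2.10 turns then give 8.67% of left-handed product. The computed flask holds 8.22%, with 11.8% reacted.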